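The earlier runs and the new flask stem from a simulated flask for an exercise, and the scatter is random.

1. I rank these flasks by one count: how many powers of ten the complex with one exchanged loses during the run.

| setting | winter | summer | midnight | Saturday's | Tuesday's | Friday's |
|---|---|---|---|---|---|---|
| starting complex | 1 mM | 1 mM | 1 mM | 1.0 mM | 1.0 mM | 1.0 mM |
| incoming ligand | 0.46 mM | 1.1 mM | 2.1 mM | 0.500 mM | 2.00 mM | 3.00 mM |
| leaving ligand | 5 mM | 5 mM | 5 mM | 5.00 mM | 5.00 mM | 5.00 mM |
| remark | run made earlier | run made earlier | run made earlier |  |  |  |
| time |  |  |  | 10 min | 10 min | 10 min |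

| run | time / min | complex with one exchanged / % | complex with three exchanged / % |
|---|---|---|---|
| winter | 0.833 | 20.4 | 0.2 |
| winter | 2.50 | 18.4 | 0.2 |
| winter | 5.00 | 13.3 | 0.2 |
| winter | 8.00 | 9.6 | 0.4 |
| winter | 10.0 | 7.8 | 0 |
| summer | 2.00 | 20.2 | 0.6 |
| summer | 4.00 | 18.2 | 1.1 |
| summer | 6.00 | 16.2 | 0.6 |
| summer | 8.00 | 15.0 | 0.8 |
| summer | 10.0 | 13.0 | 0.4 |
| midnight | 0.833 | 10.0 | 4.9 |
| midnight | 2.50 | 3.7 | 8.7 |
| midnight | 5.00 | 1.9 | 10.8 |
| midnight | 8.00 | 0.9 | 12.0 |
| midnight | 10.0 | 0.1 | 12.8 |

(standard deviation of a reading: 0.5 percentage points)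

- the earlier runs were read with a standard deviation of 0.5 percentage points

1. complex with one exchanged at the end, in percent of the starting complex charged, for each flask in turn (Saturday's, Tuesday's, Friday's)

2. Two times give that count. One is the run, 10 min. The other is the decade time, the time to lose one power of ten: 22.0 min, read between winter's first and last readings.

3. In winter, each reading after the first is lower, so I count from the first. That gives 0.418 decades. Saturday's charge of 0.500 mM lies next to winter's 0.46 mM, so I reckon Saturday's at winter's last reading, 7.8%.

4. Midnight's first and third readings give a decade time of 5.78 min, shorter than winter's. Each of those two readings carries a scatter of 0.5 points. Tuesday's charge of 2.00 mM lies next to midnight's 2.1 mM, so I reckon Tuesday's at 0.259%. Friday's charge exceeds midnight's, so I put it below that figure.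

5. The forecast says 8.4%, 1% and 0.1%, holding that "a steep threshold lies between 1.1 and 2.1 mM". My Saturday's and Tuesday's figures are lower.

6. The flasks give 8.81%, 2.28% and <0.001%, and the forecast holds within its margin.

    starting complex + incoming ligand → leaving ligand + complex with one exchanged (k = 48.3 L mol⁻¹ s⁻¹)
    complex with one exchanged + incoming ligand → leaving ligand + complex with two exchanged (k = 91.2 L mol⁻¹ s⁻¹)
    complex with two exchanged + incoming ligand → leaving ligand + complex with three exchanged (k = 2.79 L mol⁻¹ s⁻¹)
    complex with two exchanged → decomposed reagent (k = 0.00289 s⁻¹)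
    starting complex + complex with one exchanged → side product (k = 3.18 L mol⁻¹ s⁻¹)

In Saturday's, the incoming ligand, the limiting reagent, stands at 0% of its charge at 5.00 min. From then to the end, starting complex falls from 52.9% to 47.5% while side product, which counts as two in each percentage, rises from 20.1% to 30.8%. Saturday's decade time over that stretch is 24.2 min, against winter's 22.0 min. Tuesday's holds 2.03% of its incoming ligand at 5.00 min, and its decade time from there is 35.1 min, longer than midnight's 5.78 min, which was read on the earlier stretch up to 5.00 min. Tuesday's complex with one exchanged ends at 2.28%, not my 0.259%.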